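Retrosynthesis: the O–CH3 bonds masking 5-OH and 7-OH of ring A are cut last, the C2–C1' bond between the pyran ring and ring B before that, and C4–C4a and O1–C2, which take the pyran ring apart, first of all.
Enabling feature (chroman numbering): C2, C3 and C4 with the C3 isopropyl and C4 isobutyl branches are atom for atom the aldol dimer of isovaleraldehyde (C2 = CHO, C3 = C-α, C4 = C-β). The O1–C8a–C4a edge of ring A is the HO–C–CH edge of a symmetric phenol whose para carbon already holds the C6 formyl group.
Forward: rings A and B are bought. The pyran ring, the only ring made, closes in step 1 (C4–C4a, then O1–C2), ring B is joined to C2 in step 2, and step 3 frees the two phenols.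
Stereochemistry: C4 (S) comes from a chiral primary amine catalyst. C3 (R) comes from protonation, provisional in step 1 and fixed in step 2 anti to the pseudoaxial isobutyl group (3,4-cis). C2 (R) comes from arylation on the ring face free of both alkyl groups (2,3-trans).

Key step: step 1

Assumption: the pseudoenantiomer of the primary amine that leaves the Si face of C-β of the iminium ion open (giving 4S) is the one used.

Step 1
Reactants: 1 4-hydroxy-2,6-dimethoxybenzaldehyde; 2 (E)-2-isopropyl-5-methylhex-2-enal
Product: 6 (2R,3R,4S)-2-hydroxy-4-isobutyl-3-isopropyl-5,7-dimethoxychroman-6-carbaldehyde (3,4-cis lactol; 2R anomer drawn), via iminium ion 3 (not isolated), via enamine 4 (not isolated), via hydroxy aldehyde 5 (not isolated)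
Conditions: 9-amino(9-deoxy)epi-quinidine or 9-amino(9-deoxy)epi-quinine (20 mol %, pseudoenantiomer chosen for the 4S configuration), CF3CO2H (30 mol %), 2 (2 equiv), CHCl3, 40 °C
Reagents that add atoms: none
Why: Proposed new method: the primary amine condenses with the α-branched enal 2 to iminium ion 3; the carbon ortho to the hydroxyl of 1, with the phenolic proton relayed to the quinuclidine, adds to C-β (C4–C4a), rearomatisation leaves enamine 4, protonation at C3 and hydrolysis free hydroxy aldehyde 5, and its phenol oxygen adds to the aldehyde (O1–C2) to give 6. The closest known reactions are the amine-catalysed enantioselective Friedel–Crafts alkylation/hemiacetalisation of naphthols, electron-rich phenols and 4-hydroxycoumarins with β-substituted enals and the activation of α,β-disubstituted enals toward indoles by cinchona-derived primary amine salts; a formyl-bearing phenol and an α-isopropyl enal are new to both. The arene should still be competent because the reacting carbon is ortho/para to all three oxygen donors and meta to the formyl group, so the σ-complex never places charge on the formyl-bearing carbon, and imine formation between the catalyst and the doubly ortho-flanked formyl group is only a reversible resting state, as in primary-amine-catalysed aldol reactions of aromatic aldehydes. The pyran ring closes by reversible 6-exo-trig addition of the phenol oxygen to the aldehyde carbon, so the anomeric centre C2 carries no lasting information. C4 is fixed by the catalyst, which shields one face of the E,E-iminium ion so that the arene enters on the Si face of C-β (4S); C3 arises by protonation of 4, can equilibrate through 5 toward the half-chair with isopropyl equatorial and isobutyl pseudoaxial away from the 5-methoxy group (3,4-cis), and is set again under cyclic control in step 2. The step needs C- over O-alkylation, 1,4- over 1,2-addition and one sense of annulation: oxa-Michael and Mannich-type adducts revert under the acidic conditions while the C-adduct is drained as the lactol, the two ortho carbons of 1 are equivalent, and 1 has a single hydroxyl, so formyl can only end at C6 and hydrogen at C8.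

Step 2
Reactants: 6 (2R,3R,4S)-2-hydroxy-4-isobutyl-3-isopropyl-5,7-dimethoxychroman-6-carbaldehyde; 7 2,4-diformylphloroglucinol (2,4,6-trihydroxybenzene-1,3-dicarbaldehyde)
Product: 10 (2R,3R,4S)-2-(3,5-diformyl-2,4,6-trihydroxyphenyl)-4-isobutyl-3-isopropyl-5,7-dimethoxychroman-6-carbaldehyde, via oxocarbenium ion 8 (not isolated), via 4H-chromene 9 (not isolated)
Conditions: Sc(OTf)3 (20 mol %), 7 (2 equiv), MeCN, 60 °C
Reagents that add atoms: none
Why: Friedel–Crafts C-arylation of a lactol through its oxocarbenium ion, the reaction type by which acylphloroglucinols are C-glycosylated with free sugars under Sc(OTf)3, should join the only free ring carbon of 7 to C2, because ion 8 exchanges H-3 through 4H-chromene 9 and is re-protonated anti to the pseudoaxial isobutyl group (3,4-cis, 3R) and the arene then enters on the ring face free of both alkyl groups (2R), the 2,3-trans diequatorial outcome that reversible O1–C2 opening under the acid also favours.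

Step 3
Reactants: 10 (2R,3R,4S)-2-(3,5-diformyl-2,4,6-trihydroxyphenyl)-4-isobutyl-3-isopropyl-5,7-dimethoxychroman-6-carbaldehyde
Product: 11 (2R,3R,4S)-2-(3,5-diformyl-2,4,6-trihydroxyphenyl)-5,7-dihydroxy-4-isobutyl-3-isopropylchroman-6-carbaldehyde (CNP0328914.1)
Conditions: BBr3 (10 equiv), CH2Cl2, −78 to 0 °C; then H2O
Reagents that add atoms: none
Why: Lewis-acid cleavage of aryl methyl ethers with BBr3, standard for turning 2,6-dimethoxybenzaldehydes into 2,6-dihydroxybenzaldehydes, should remove both methyl groups because each methoxy oxygen flanks the C6 formyl group, while boron bound to the formyl and phenol oxygens makes rings A and B electron-poor and so keeps O1–C2 and the three stereocenters untouched.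

Compound list
1 | 4-hydroxy-2,6-dimethoxybenzaldehyde | COc1cc(O)cc(OC)c1C=O | starting material
2 | (E)-2-isopropyl-5-methylhex-2-enal | CC(C)C/C=C(/C=O)C(C)C | starting material
3 | (E,E)-iminium ion formed from 2 and the cinchona-derived primary amine (cation; counter-ion trifluoroacetate; the SMILES of 3 and 4 omit the stereocenters of the catalyst) | CC(C)C/C=C(/C=[NH+]/C(c1ccnc2ccc(OC)cc12)C1CC2CCN1CC2C=C)C(C)C | intermediate
4 | catalyst-bound enamine after C4–C4a bond formation and rearomatisation (4S in chroman numbering; drawn E) | CC(C)C[C@H](c1c(O)cc(OC)c(C=O)c1OC)/C(C(C)C)=C/NC(c1ccnc2ccc(OC)cc12)C1CC2CCN1CC2C=C | intermediate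
5 | (2R,3S)-3-(3-formyl-6-hydroxy-2,4-dimethoxyphenyl)-2-isopropyl-5-methylhexanal | CC(C)C[C@H](c1c(O)cc(OC)c(C=O)c1OC)[C@H](C=O)C(C)C | intermediate
6 | (2R,3R,4S)-2-hydroxy-4-isobutyl-3-isopropyl-5,7-dimethoxychroman-6-carbaldehyde (3,4-cis; anomers interconvert, 2R drawn) | CC(C)C[C@@H]1c2c(cc(OC)c(C=O)c2OC)O[C@@H](O)[C@@H]1C(C)C | intermediate
7 | 2,4-diformylphloroglucinol (2,4,6-trihydroxybenzene-1,3-dicarbaldehyde) | O=Cc1c(O)cc(O)c(C=O)c1O | starting material
8 | (3R,4S)-6-formyl-4-isobutyl-3-isopropyl-5,7-dimethoxy-3,4-dihydrochromenylium (cation) | CC(C)C[C@@H]1c2c(cc(OC)c(C=O)c2OC)[O+]=C[C@@H]1C(C)C | intermediate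
9 | (4S)-4-isobutyl-3-isopropyl-5,7-dimethoxy-4H-chromene-6-carbaldehyde | CC(C)C[C@@H]1c2c(cc(OC)c(C=O)c2OC)OC=C1C(C)C | intermediate
10 | (2R,3R,4S)-2-(3,5-diformyl-2,4,6-trihydroxyphenyl)-4-isobutyl-3-isopropyl-5,7-dimethoxychroman-6-carbaldehyde (2,3-trans, 3,4-cis) | CC(C)C[C@@H]1c2c(cc(OC)c(C=O)c2OC)O[C@@H](c2c(O)c(C=O)c(O)c(C=O)c2O)[C@@H]1C(C)C | intermediate
11 | (2R,3R,4S)-2-(3,5-diformyl-2,4,6-trihydroxyphenyl)-5,7-dihydroxy-4-isobutyl-3-isopropylchroman-6-carbaldehyde (CNP0328914.1) | CC(C)C[C@@H]1c2c(cc(O)c(C=O)c2O)O[C@@H](c2c(O)c(C=O)c(O)c(C=O)c2O)[C@@H]1C(C)C | target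

Total step count: 3. Longest linear sequence: 3.

Steps most likely to fail

Step 1 (the labelled step). Attack of the formyl-bearing arene on a hindered α-isopropyl iminium ion may be too slow, the catalyst may rest as the aryl aldimine, and face selection at C-β may be weak.
- The fallback sets out from 1 and 2 and returns at 6. It makes the same C4–C4a bond with a metalated arene and a stoichiometric chiral amine, using known reactions only.
- MOMCl and i-Pr2NEt convert 1 into 2,6-dimethoxy-4-(methoxymethoxy)benzaldehyde F1.
- N,N'-dimethylethylenediamine in refluxing toluene masks the formyl group as the aminal 2-[2,6-dimethoxy-4-(methoxymethoxy)phenyl]-1,3-dimethylimidazolidine F2.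
- n-BuLi (THF, 0 °C) removes the only kind of ring hydrogen, flanked by OMe and OMOM, to give the aryllithium F3, and MgBr2·OEt2 turns it into the arylmagnesium bromide F4.
- Separately, 2 is condensed with tert-butyl (R)-2-amino-3,3-dimethylbutanoate (D-tert-leucine tert-butyl ester; 4 Å sieves, CH2Cl2) to the chiral 1-azadiene F5.
- Auxiliary-controlled 1,4-addition of F4 to F5 follows (THF, −40 °C). Magnesium is held by the imine nitrogen and the ester carbonyl, and the aryl group is delivered anti to the tert-butyl group. An aqueous quench should then give the β-aryl aldimine F6 with C4 as S.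
- Aqueous HCl in THF hydrolyses imine, aminal and MOM ether in one operation, and the freed 5 closes to 6.

Step 2. Capture of ion 8 by the twice-deactivated arene may lag behind self-alkylation at C8 of ring A or the build-up of 9.
- The fallback sets out from 6 and 7 and returns at 10. It reverses the roles at C2.
- Under ethylenediammonium diacetate in MeCN at 60–80 °C, the open form 5 undergoes Knoevenagel-type condensation with the nucleophilic carbon of 7, now activated as its phenoxide. This is the way formylphloroglucinol meroterpenoids are assembled from aldehydes.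
- Loss of water gives the ring B ortho-quinone methide F7.
- The ring A phenol, the only hydroxyl within reach, adds to its exocyclic carbon (6-exo-trig oxa-Michael). This closure is reversible and should give the 2,3-trans chroman 10.

Step 3. Cleavage may stall after the first ether once boron is chelated between the new phenoxide and the formyl oxygen. Forcing may then open O1–C2, so that the freed 5-oxygen closes instead (Wessely–Moser-type migration) or C2 epimerises.
- The fallback sets out from 2 and 7 and returns at 11. It uses ethers that leave under neutral conditions.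
- Purchased 3,5-bis(benzyloxy)phenol F8 is formylated para to its hydroxyl by the Vilsmeier–Haack reaction (POCl3, DMF) to 2,6-bis(benzyloxy)-4-hydroxybenzaldehyde F9.
- F9 and 2 under the conditions of step 1 should give the dibenzyl lactol F10.
- F10 and 7 under the conditions of step 2 should give the dibenzyl ether F11.
- Hydrogenolysis (H2, 1 atm, Pd/C, EtOAc, stopped after two equivalents) removes both benzyl groups without acid and gives 11.

Further compounds
F1 | step 1 | 2,6-dimethoxy-4-(methoxymethoxy)benzaldehyde | COCOc1cc(OC)c(C=O)c(OC)c1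
F2 | step 1 | 2-[2,6-dimethoxy-4-(methoxymethoxy)phenyl]-1,3-dimethylimidazolidine | COCOc1cc(OC)c(C2N(C)CCN2C)c(OC)c1
F3 | step 1 | [3-(1,3-dimethylimidazolidin-2-yl)-2,4-dimethoxy-6-(methoxymethoxy)phenyl]lithium | COCOc1cc(OC)c(C2N(C)CCN2C)c(OC)c1[Li]
F4 | step 1 | [3-(1,3-dimethylimidazolidin-2-yl)-2,4-dimethoxy-6-(methoxymethoxy)phenyl]magnesium bromide | COCOc1cc(OC)c(C2N(C)CCN2C)c(OC)c1[Mg]Br
F5 | step 1 | tert-butyl (R)-2-{(E)-[(E)-2-isopropyl-5-methylhex-2-enylidene]amino}-3,3-dimethylbutanoate | CC(C)C/C=C(/C=N/[C@@H](C(=O)OC(C)(C)C)C(C)(C)C)C(C)C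
F6 | step 1 | tert-butyl (R)-2-{(E)-[(2R,3S)-3-[3-(1,3-dimethylimidazolidin-2-yl)-2,4-dimethoxy-6-(methoxymethoxy)phenyl]-2-isopropyl-5-methylhexylidene]amino}-3,3-dimethylbutanoate | CC(C)C[C@H](c1c(OCOC)cc(OC)c(C2N(C)CCN2C)c1OC)[C@H](/C=N/[C@@H](C(=O)OC(C)(C)C)C(C)(C)C)C(C)C
F7 | step 2 | ring B ortho-quinone methide from 5 and 7 (exocyclic C2=C1' bond; C3 and C4 arranged as in 5) | CC(C)C[C@H](c1c(O)cc(OC)c(C=O)c1OC)[C@H](C=C1C(=O)C(C=O)=C(O)C(C=O)=C1O)C(C)C
F8 | step 3 | 3,5-bis(benzyloxy)phenol (purchased) | Oc1cc(OCc2ccccc2)cc(OCc2ccccc2)c1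
F9 | step 3 | 2,6-bis(benzyloxy)-4-hydroxybenzaldehyde | O=Cc1c(OCc2ccccc2)cc(O)cc1OCc1ccccc1
F10 | step 3 | (2R,3R,4S)-5,7-bis(benzyloxy)-2-hydroxy-4-isobutyl-3-isopropylchroman-6-carbaldehyde (2R anomer drawn) | CC(C)C[C@@H]1c2c(cc(OCc3ccccc3)c(C=O)c2OCc2ccccc2)O[C@@H](O)[C@@H]1C(C)C
F11 | step 3 | (2R,3R,4S)-5,7-bis(benzyloxy)-2-(3,5-diformyl-2,4,6-trihydroxyphenyl)-4-isobutyl-3-isopropylchroman-6-carbaldehyde | CC(C)C[C@@H]1c2c(cc(OCc3ccccc3)c(C=O)c2OCc2ccccc2)O[C@@H](c2c(O)c(C=O)c(O)c(C=O)c2O)[C@@H]1C(C)C
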